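**Plan**

- Numbering as in eudesmane (ring A: C1–C5 and C10; ring B: C5–C10; C14 on C10, C15 on C4, isopropyl on C7). Retrosynthesis: the ester C–O bond is cut first (eudesm-3-en-6β-ol plus silyl-protected (E)-p-coumaric acid); the alcohol goes back through the 3-en-6-one to eudesma-2,4-dien-6-one; this dienone is cut at C5–C10 and C2–C3 in one operation to an open-chain keto-enal; C5–C6 and C10–C1 are cut last (two Grignard additions) to a nine-carbon keto acid.
- Enabling feature: the C6 carbonyl makes C5 (α) and, through the isopropenyl group on C4, the terminal carbon that becomes C3 (γ) a 1,3-bis-nucleophile. The β,β-disubstituted enal C10=C1–C2 is a 1,3-bis-electrophile. The tether C6–C7–C8–C9 makes the first closure six-membered, and the two one-carbon groups on C4 are equivalent, so no regiochemical choice arises.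
- Forward: (−)-menthone is dehydrogenated to (S)-piperitone and ozonised to the acyclic keto acid. Vinyl and 2-methylallyl Grignard additions and an oxidative allylic transposition give the keto-enal. One amine-catalysed cascade closes ring B (C5–C10) and then ring A (C2–C3). 1,6-Reduction, ketone reduction and acylation follow.
- Stereochemistry: C7 comes from (−)-menthone. C10 is set in the cascade by 1,4-induction from C7. C5 is set by kinetic protonation of a dienolate anti to the angular methyl group. C6 is set by hydride attack anti to the same methyl group.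

Key step: step 8

Remark: the enal formed in step 7 is expected as an E/Z mixture and is taken on as such, since both isomers should converge in the cascade; (−)-menthone is taken as the commercial (2S,5R) isomer.

**Route**

Step 1
Reactants: 1 (−)-menthone, (2S,5R)-5-methyl-2-(propan-2-yl)cyclohexan-1-one
Product: 2 trimethyl{[(3R,6S)-3-methyl-6-(propan-2-yl)cyclohex-1-en-1-yl]oxy}silane
Conditions: LiN(i-Pr)2, THF, −78 °C; Me3SiCl, −78 °C to rt
Reagents that add atoms: chlorotrimethylsilane, C[Si](C)(C)Cl
Why: Kinetic deprotonation removes a proton from the unhindered ring CH2 next to the carbonyl and not from the isopropyl-bearing methine (the future C7), and O-silylation fixes that enolate (regioselective silyl enol ether formation), so the stereocentre is untouched.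

Step 2
Reactants: 2 trimethyl{[(3R,6S)-3-methyl-6-(propan-2-yl)cyclohex-1-en-1-yl]oxy}silane
Product: 3 (S)-piperitone, (6S)-3-methyl-6-(propan-2-yl)cyclohex-2-en-1-one
Conditions: Pd(OAc)2 (10 mol %), O2 (1 atm), DMSO, rt
Reagents that add atoms: none
Why: Saegusa–Ito oxidation (palladation of the silyl enol ether, β-hydride elimination from the methyl-bearing carbon, reoxidation of the palladium by O2) should give the conjugated enone under neutral conditions that leave the isopropyl-bearing stereocentre intact.

Step 3
Reactants: 3 (S)-piperitone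
Product: 5 (2S)-5-oxo-2-(propan-2-yl)hexanoic acid, via α-keto acid 4 (not isolated)
Conditions: O3, CH2Cl2, −78 °C; then 30% aq. H2O2, AcOH, rt
Reagents that add atoms: ozone, [O-][O+]=O; hydrogen peroxide, OO
Why: Ozonolysis of the enone C=C bond with oxidative work-up leaves a methyl ketone (C10 with C14) and, after oxidative decarboxylation of the α-keto acid by H2O2, the C6 carboxylic acid, the stereocentre being inert in the non-basic medium.

Step 4
Reactants: 5 (2S)-5-oxo-2-(propan-2-yl)hexanoic acid
Product: 7 (2S)-N-methoxy-N-methyl-5-oxo-2-(propan-2-yl)hexanamide, via acyl imidazole 6 (not isolated)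
Conditions: 1,1'-carbonyldiimidazole, CH2Cl2, rt; then MeNH(OMe)·HCl, rt
Reagents that add atoms: N,O-dimethylhydroxylamine hydrochloride, CNOC.Cl
Why: Weinreb amide formation through the acyl imidazole needs no strong base, so the methyl ketone and the α-stereocentre should both survive.

Step 5
Reactants: 7 (2S)-N-methoxy-N-methyl-5-oxo-2-(propan-2-yl)hexanamide
Product: 8 (2S)-5-hydroxy-N-methoxy-N,5-dimethyl-2-(propan-2-yl)hept-6-enamide (both C5 epimers)
Conditions: CH2=CHMgBr (1.1 equiv), THF, −78 °C; aq. NH4Cl
Reagents that add atoms: vinylmagnesium bromide, C=C[Mg]Br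
Why: Grignard 1,2-addition to the methyl ketone is much faster at −78 °C than attack on the α-branched Weinreb amide, so the tertiary vinyl carbinol should form chemoselectively, and its new carbinol centre is erased in step 7 and needs no control.

Step 6
Reactants: 8 (2S)-5-hydroxy-N-methoxy-N,5-dimethyl-2-(propan-2-yl)hept-6-enamide
Product: 9 (5S)-8-hydroxy-2,8-dimethyl-5-(propan-2-yl)deca-1,9-dien-4-one (both C8 epimers)
Conditions: CH2=C(CH3)CH2MgCl (2.5 equiv), THF, −78 to 0 °C; cold aq. NH4Cl
Reagents that add atoms: 2-methylallylmagnesium chloride, CC(=C)C[Mg]Cl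
Why: Weinreb ketone synthesis, in which the allylic Grignard reagent (after one equivalent is spent on the hydroxyl group) adds once to give a chelated tetrahedral intermediate that releases the β,γ-unsaturated ketone only on work-up, which prevents over-addition, enolisation at the stereocentre and isomerisation into conjugation.

Step 7
Reactants: 9 (5S)-8-hydroxy-2,8-dimethyl-5-(propan-2-yl)deca-1,9-dien-4-one
Product: 10 (2E,6S)-3,9-dimethyl-7-oxo-6-(propan-2-yl)deca-2,9-dienal (with its 2Z isomer)
Conditions: pyridinium chlorochromate (C5H5NH)[CrO3Cl] (2.5 equiv), powdered 4 Å molecular sieves, CH2Cl2, rt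
Reagents that add atoms: pyridinium chlorochromate, [O-][Cr](=O)(=O)Cl.c1cc[nH+]cc1
Why: Babler–Dauben oxidative transposition, in which the tertiary allylic chromate ester undergoes a [3,3]-sigmatropic shift to the primary allylic chromate and is oxidised to the β,β-disubstituted enal, while the isolated ketone and the 1,1-disubstituted alkene are inert to the reagent.

Step 8
Reactants: 10 (2E,6S)-3,9-dimethyl-7-oxo-6-(propan-2-yl)deca-2,9-dienal (E/Z mixture)
Product: 12 (2S,4aS)-4a,8-dimethyl-2-(propan-2-yl)-3,4,4a,5-tetrahydro-2H-naphthalen-1-one (eudesma-2,4-dien-6-one), via Michael adduct 11 (not isolated)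
Conditions: pyrrolidine (30 mol %), PhCO2H (30 mol %), toluene, 60 °C
Reagents that add atoms: none
Why: Proposed new method: pyrrolidinium benzoate converts the enal into its iminium ion, whose β-carbon C10 is attacked by C5 of the dienol of the β,γ-unsaturated ketone (Michael addition giving 11), after which re-enolisation through C5 makes the terminal isopropenyl carbon C3 a vinylogous donor that adds to the C2 iminium and loses the amine by vinylogous E1cB to give the dienone; the closest known reaction type is the amine-catalysed Robinson annulation (Michael addition followed by aldol condensation) in its formal [3+3] variant with vinylogous donors. Ring B closes by a 6-(enolendo)-exo-trig Michael addition and ring A by a 6-(enolendo)-exo-trig vinylogous Mannich/aldol condensation, both favoured modes. C10, the only new stereocentre that persists, should be set by the C7 isopropyl group through a chair-like transition state of the Michael closure in which the isopropyl group and the iminium-bearing arm (C1) are equatorial and C14 is axial, which places C14 cis to the isopropyl group; C5 ends sp2 and needs no control. The step needs C5 and not C7 to act as donor (C5–H is allylic and on a CH2, C7–H is tertiary and hindered, so C7 should neither react nor epimerise), needs no choice between the two one-carbon groups on C4 (they are equivalent), and needs convergence of the E and Z enals (their iminium ions interconvert through the dienamine).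

Step 9
Reactants: 12 (2S,4aS)-4a,8-dimethyl-2-(propan-2-yl)-3,4,4a,5-tetrahydro-2H-naphthalen-1-one
Product: 13 (2S,4aR,8aR)-4a,8-dimethyl-2-(propan-2-yl)-3,4,4a,5,6,8a-hexahydro-2H-naphthalen-1-one (eudesm-3-en-6-one)
Conditions: Li (2.2 equiv), t-BuOH (1.0 equiv), NH3(l)/THF, −78 °C; then solid NH4Cl, −78 °C
Reagents that add atoms: none
Why: Dissolving-metal 1,6-reduction of a linearly conjugated dienone (Birch-type reduction, a known course for steroidal 4,6-dien-3-ones) puts hydrogen on C2 and leaves the C5=C6 lithium dienolate, whose kinetic protonation at the α-carbon C5 should occur anti to the angular methyl group C14, which stands perpendicular to the dienolate plane, and so give the trans-fused β,γ-unsaturated ketone with 5α-H.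

Step 10
Reactants: 13 (2S,4aR,8aR)-4a,8-dimethyl-2-(propan-2-yl)-3,4,4a,5,6,8a-hexahydro-2H-naphthalen-1-one
Product: 14 (1R,2S,4aR,8aR)-4a,8-dimethyl-2-(propan-2-yl)-1,2,3,4,4a,5,6,8a-octahydronaphthalen-1-ol (eudesm-3-en-6β-ol)
Conditions: LiBH(s-Bu)3 (L-selectride), THF, −78 °C; then aq. NaOH, H2O2, 0 °C
Reagents that add atoms: none
Why: Diastereoselective ketone reduction, in which the bulky hydride attacks C6 from the equatorial α direction because the axial β trajectory is blocked by the syn-axial C14 methyl group, should give the axial 6β alcohol.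

Step 11
Reactants: 15 (E)-p-coumaric acid, (2E)-3-(4-hydroxyphenyl)prop-2-enoic acid
Product: 17 (2E)-3-{4-[(tert-butyldimethylsilyl)oxy]phenyl}prop-2-enoic acid, via bis-silyl derivative 16 (not isolated)
Conditions: t-BuMe2SiCl (2.2 equiv), imidazole, DMF, rt; then AcOH/THF/H2O, rt
Reagents that add atoms: tert-butyldimethylsilyl chloride, CC(C)(C)[Si](C)(C)Cl
Why: Silyl protection, in which both the phenol and the acid are silylated and the labile silyl ester is then hydrolysed selectively, leaves only the phenol masked.

Step 12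
Reactants: 14 (1R,2S,4aR,8aR)-4a,8-dimethyl-2-(propan-2-yl)-1,2,3,4,4a,5,6,8a-octahydronaphthalen-1-ol; 17 (2E)-3-{4-[(tert-butyldimethylsilyl)oxy]phenyl}prop-2-enoic acid
Product: 19 (1R,2S,4aR,8aR)-4a,8-dimethyl-2-(propan-2-yl)-1,2,3,4,4a,5,6,8a-octahydronaphthalen-1-yl (2E)-3-{4-[(tert-butyldimethylsilyl)oxy]phenyl}prop-2-enoate, via mixed anhydride 18 (not isolated)
Conditions: 17, 2,4,6-Cl3C6H2COCl, Et3N, toluene, rt; then 14, DMAP, toluene, 80 °C
Reagents that add atoms: none
Why: Yamaguchi esterification through the mixed anhydride and the acylpyridinium ion is suited to hindered secondary alcohols and keeps the C6 configuration because the C–O bond of the alcohol is not broken.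

Step 13
Reactants: 19 (1R,2S,4aR,8aR)-4a,8-dimethyl-2-(propan-2-yl)-1,2,3,4,4a,5,6,8a-octahydronaphthalen-1-yl (2E)-3-{4-[(tert-butyldimethylsilyl)oxy]phenyl}prop-2-enoate
Product: 20 (1R,2S,4aR,8aR)-4a,8-dimethyl-2-(propan-2-yl)-1,2,3,4,4a,5,6,8a-octahydronaphthalen-1-yl (2E)-3-(4-hydroxyphenyl)prop-2-enoate (CNP0220414.1)
Conditions: Bu4NF (1.1 equiv), AcOH (1.2 equiv), THF, 0 °C
Reagents that add atoms: none
Why: Fluoride-mediated desilylation of the aryl silyl ether, buffered with acetic acid so that the phenoxide cannot attack the cinnamate ester, should free the phenol and give the target.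

**Compound list**

1 | (−)-menthone, (2S,5R)-5-methyl-2-(propan-2-yl)cyclohexan-1-one | CC(C)[C@@H]1CC[C@@H](C)CC1=O | starting material
2 | trimethyl{[(3R,6S)-3-methyl-6-(propan-2-yl)cyclohex-1-en-1-yl]oxy}silane | CC(C)[C@@H]1CC[C@@H](C)C=C1O[Si](C)(C)C | intermediate
3 | (S)-piperitone, (6S)-3-methyl-6-(propan-2-yl)cyclohex-2-en-1-one | CC(C)[C@@H]1CCC(C)=CC1=O | intermediate
4 | (3S)-2,6-dioxo-3-(propan-2-yl)heptanoic acid (α-keto acid, not isolated) | CC(C)[C@H](CCC(C)=O)C(=O)C(=O)O | intermediate
5 | (2S)-5-oxo-2-(propan-2-yl)hexanoic acid | CC(C)[C@H](CCC(C)=O)C(=O)O | intermediate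
6 | (2S)-1-(1H-imidazol-1-yl)-2-(propan-2-yl)hexane-1,5-dione (acyl imidazole, not isolated) | CC(C)[C@H](CCC(C)=O)C(=O)n1ccnc1 | intermediate
7 | (2S)-N-methoxy-N-methyl-5-oxo-2-(propan-2-yl)hexanamide | CC(C)[C@H](CCC(C)=O)C(=O)N(C)OC | intermediate
8 | (2S)-5-hydroxy-N-methoxy-N,5-dimethyl-2-(propan-2-yl)hept-6-enamide, both C5 epimers | CC(C)[C@H](CCC(C)(O)C=C)C(=O)N(C)OC | intermediate
9 | (5S)-8-hydroxy-2,8-dimethyl-5-(propan-2-yl)deca-1,9-dien-4-one, both C8 epimers | CC(C)[C@H](CCC(C)(O)C=C)C(=O)CC(C)=C | intermediate
10 | (2E,6S)-3,9-dimethyl-7-oxo-6-(propan-2-yl)deca-2,9-dienal, E isomer drawn, used with the 2Z isomer | CC(C)[C@H](CC/C(C)=C/C=O)C(=O)CC(C)=C | intermediate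
11 | 2-[(1S,4S)-1-methyl-3-oxo-4-(propan-2-yl)-2-(prop-1-en-2-yl)cyclohexyl]acetaldehyde, both C2 epimers (Michael adduct, not isolated) | O=CC[C@]1(C)CC[C@@H](C(C)C)C(=O)C1C(C)=C | intermediate
12 | (2S,4aS)-4a,8-dimethyl-2-(propan-2-yl)-3,4,4a,5-tetrahydro-2H-naphthalen-1-one (eudesma-2,4-dien-6-one) | CC1=C2C(=O)[C@H](C(C)C)CC[C@@]2(C)CC=C1 | intermediate
13 | (2S,4aR,8aR)-4a,8-dimethyl-2-(propan-2-yl)-3,4,4a,5,6,8a-hexahydro-2H-naphthalen-1-one (eudesm-3-en-6-one) | CC1=CCC[C@]2(C)CC[C@@H](C(C)C)C(=O)[C@@H]12 | intermediate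
14 | (1R,2S,4aR,8aR)-4a,8-dimethyl-2-(propan-2-yl)-1,2,3,4,4a,5,6,8a-octahydronaphthalen-1-ol (eudesm-3-en-6β-ol) | CC1=CCC[C@]2(C)CC[C@@H](C(C)C)[C@@H](O)[C@@H]12 | intermediate
15 | (E)-p-coumaric acid, (2E)-3-(4-hydroxyphenyl)prop-2-enoic acid | OC(=O)/C=C/c1ccc(O)cc1 | starting material
16 | tert-butyldimethylsilyl (2E)-3-{4-[(tert-butyldimethylsilyl)oxy]phenyl}prop-2-enoate (not isolated) | CC(C)(C)[Si](C)(C)OC(=O)/C=C/c1ccc(O[Si](C)(C)C(C)(C)C)cc1 | intermediate
17 | (2E)-3-{4-[(tert-butyldimethylsilyl)oxy]phenyl}prop-2-enoic acid | OC(=O)/C=C/c1ccc(O[Si](C)(C)C(C)(C)C)cc1 | intermediate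
18 | (2E)-3-{4-[(tert-butyldimethylsilyl)oxy]phenyl}prop-2-enoic 2,4,6-trichlorobenzoic anhydride (not isolated) | O=C(/C=C/c1ccc(O[Si](C)(C)C(C)(C)C)cc1)OC(=O)c1c(Cl)cc(Cl)cc1Cl | intermediate
19 | (1R,2S,4aR,8aR)-4a,8-dimethyl-2-(propan-2-yl)-1,2,3,4,4a,5,6,8a-octahydronaphthalen-1-yl (2E)-3-{4-[(tert-butyldimethylsilyl)oxy]phenyl}prop-2-enoate | CC1=CCC[C@]2(C)CC[C@@H](C(C)C)[C@@H](OC(=O)/C=C/c3ccc(O[Si](C)(C)C(C)(C)C)cc3)[C@@H]12 | intermediate
20 | (1R,2S,4aR,8aR)-4a,8-dimethyl-2-(propan-2-yl)-1,2,3,4,4a,5,6,8a-octahydronaphthalen-1-yl (2E)-3-(4-hydroxyphenyl)prop-2-enoate, CNP0220414.1 | CC1=CCC[C@]2(C)CC[C@@H](C(C)C)[C@@H](OC(=O)/C=C/c3ccc(O)cc3)[C@@H]12 | target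

**Step count and risks**

Total: 13 steps. Longest linear sequence: 12 steps (steps 1–10, 12 and 13, from (−)-menthone).

Steps most likely to fail:

1. Step 8 (Proposed new method). What may go wrong: poor facial selectivity at C10 in the Michael closure, failure of the second (vinylogous) closure, isomerisation of the β,γ-unsaturated ketone into conjugation as a dead end, or slow epimerisation at C7. Fallback with known chemistry, in which ring B is kept intact from the pool and ring A is built by conjugate addition and aldol cyclodehydration; it sets out from 3 and comes back at 13, replacing steps 3–9. Copper-catalysed conjugate addition of the Grignard reagent from 2-(3-chloropropyl)-2-methyl-1,3-dioxolane and Mg to (S)-piperitone 3 (CuBr·SMe2, THF, −30 °C) should make C10 quaternary, the chain being expected to enter trans to the isopropyl group, and give (3R,6S)-3-methyl-3-[3-(2-methyl-1,3-dioxolan-2-yl)propyl]-6-(propan-2-yl)cyclohexan-1-one F1. Aqueous HCl in THF would unmask (3R,6S)-3-methyl-3-(4-oxopentyl)-6-(propan-2-yl)cyclohexan-1-one F2, and aldol cyclodehydration between C5 and C4 (TsOH, toluene, reflux) would give (2S,4aR)-4a,8-dimethyl-2-(propan-2-yl)-3,4,4a,5,6,7-hexahydro-2H-naphthalen-1-one F3 (eudesm-4-en-6-one). Deconjugation through the potassium dienolate (KOt-Bu, t-BuOH, rt, then rapid quench with cold aq. AcOH) would lead to 13, any C7 epimer being removed by chromatography.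

2. Step 9. What may go wrong: over-reduction, protonation of the dienolate at C3 instead of C5 or from the β face, and reconjugation of the sensitive β,γ-unsaturated ketone during work-up. Fallback that avoids the β,γ-unsaturated ketone altogether; it sets out from 12 and comes back at 14, replacing steps 9 and 10. 1,2-Reduction of 12 (NaBH4, CeCl3·7H2O, MeOH, −40 °C), with hydride entering anti to C14, would give (1R,2S,4aS)-4a,8-dimethyl-2-(propan-2-yl)-1,2,3,4,4a,5-hexahydronaphthalen-1-ol F4. 1,4-Hydrogenation of its homoannular s-cis diene C2=C3–C4=C5 with (η6-naphthalene)Cr(CO)3 under H2 in THF should add hydrogen to C2 and C5 from the α face and leave the C3=C4 double bond, which gives 14.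

3. Step 12. What may go wrong: slow acylation of the axial C6 hydroxyl group, which is flanked by C5 and the isopropyl-bearing C7 and is syn-axial to C14, with decomposition of the mixed anhydride or elimination on prolonged heating. Fallback that acylates with a small acyl donor and builds the cinnamate double bond afterwards; it sets out from 14 and comes back at 19. Acylation of 14 with diethylphosphonoacetic acid and N,N'-dicyclohexylcarbodiimide (by way of the derived ketene, CH2Cl2, rt) would give (1R,2S,4aR,8aR)-4a,8-dimethyl-2-(propan-2-yl)-1,2,3,4,4a,5,6,8a-octahydronaphthalen-1-yl 2-(diethoxyphosphoryl)acetate F5. Horner–Wadsworth–Emmons olefination with commercial 4-[(tert-butyldimethylsilyl)oxy]benzaldehyde (LiCl, DBU, MeCN, rt) would then give the (E)-cinnamate 19.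

**Further compounds**

F1 | step 8 | (3R,6S)-3-methyl-3-[3-(2-methyl-1,3-dioxolan-2-yl)propyl]-6-(propan-2-yl)cyclohexan-1-one | CC(C)[C@@H]1CC[C@@](C)(CCCC2(C)OCCO2)CC1=O
F2 | step 8 | (3R,6S)-3-methyl-3-(4-oxopentyl)-6-(propan-2-yl)cyclohexan-1-one | CC(C)[C@@H]1CC[C@@](C)(CCCC(C)=O)CC1=O
F3 | step 8 | (2S,4aR)-4a,8-dimethyl-2-(propan-2-yl)-3,4,4a,5,6,7-hexahydro-2H-naphthalen-1-one | CC1=C2C(=O)[C@H](C(C)C)CC[C@@]2(C)CCC1
F4 | step 9 | (1R,2S,4aS)-4a,8-dimethyl-2-(propan-2-yl)-1,2,3,4,4a,5-hexahydronaphthalen-1-ol | CC1=C2[C@H](O)[C@H](C(C)C)CC[C@@]2(C)CC=C1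
F5 | step 12 | (1R,2S,4aR,8aR)-4a,8-dimethyl-2-(propan-2-yl)-1,2,3,4,4a,5,6,8a-octahydronaphthalen-1-yl 2-(diethoxyphosphoryl)acetate | CC1=CCC[C@]2(C)CC[C@@H](C(C)C)[C@@H](OC(=O)CP(=O)(OCC)OCC)[C@@H]12
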